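The readings are simulated with constants of no real substance, noise included.

A small charge of free catalyst, 0.069 mM in the ash run, left 37.1% of the starting material unused at the last reading, and I wanted to know where the partner had gone. I kept a ledger of it.

| setting | ash | cedar | alder | south | north-west |
|---|---|---|---|---|---|
| starting material | 10 mM | 10 mM | 10 mM | 10 mM | 10 mM |
| partner | 11 mM | 11 mM | 12 mM | 11.0 mM | 20.0 mM |
| free catalyst | 0.069 mM | 0.19 mM | 0.25 mM | 0.25 mM | 0.080 mM |
| remark | run made earlier | run made earlier | run made earlier |  |  |
| time |  |  |  | 3.0 h | 3.0 h |

| run | time / min | target / % | starting material / % |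
|---|---|---|---|
| ash | 8.00 | 31.0 | 67.8 |
| ash | 25.0 | 49.6 | 46.9 |
| ash | 40.0 | 53.2 | 42.5 |
| ash | 60.0 | 53.5 | 39.4 |
| ash | 90.0 | 51.7 | 37.1 |
| cedar | 20.0 | 71.6 | 25.3 |
| cedar | 40.0 | 74.7 | 20.6 |
| cedar | 50.0 | 75.4 | 20.0 |
| cedar | 80.0 | 74.0 | 18.3 |
| cedar | 90.0 | 73.1 | 17.9 |
| alder | 20.0 | 82.1 | 16.0 |
| alder | 40.0 | 84.8 | 11.8 |
| alder | 50.0 | 85.4 | 11.1 |
| alder | 80.0 | 84.6 | 9.8 |
| alder | 90.0 | 83.7 | 9.9 |

(scatter of a reading: 0.3 percentage points)

* the winner by amount of target, in percent of the starting material charged; "neither" if no more than 2 percentage points parts them (south / north-west / neither)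
* how much target is there at the end, in percent of the starting material charged: south
* how much target is there at the end, in percent of the starting material charged: north-west



In the cedar run, late on, starting material fell 2.1 percentage points and target 2.3 points, so I read these two as consuming each other. Half of the missing percentage was therefore target once formed. This gave the target formed, F. The first entry in the partner's ledger is F, and the second is the waste W, partner lost without coupling, which I assumed was lost by a first-order decay. I treated the partner as the limiting reagent, its final amount zero. Dividing the decay rate by a coupling rate proportional to free catalyst C, starting material and partner, and setting aside the starting material lost with target, gives approximately W = (Q/C) ln(S₀/(S₀ − F)), with S₀ the starting material charged.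

Here Q is the waste constant, decay rate constant over coupling rate constant. The last readings gave 0.427 mM^2 for ash, 0.411 mM^2 for cedar and 0.407 mM^2 for alder, averaging 0.415 mM^2.

For south, Q/C is 1.66 mM, and closing the books gave F = 8.22 mM. For north-west, Q/C is 5.19 mM, and F = 8.90 mM. I therefore expected north-west to form more target than south.

The forecast differed from me: it chose south, with 76% for south and 56% for north-west, on the ground "so I read this as over-reaction with partner".

The flasks gave 76.2% for south and 83.4% for north-west, so the winner was north-west.

    starting material + free catalyst ⇌ catalyst intermediate A (K = 47.2 M⁻¹, k = 154 M⁻¹ s⁻¹)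
    partner + catalyst intermediate A ⇌ catalyst intermediate B (K = 37.0 M⁻¹, k = 58.3 M⁻¹ s⁻¹)
    catalyst intermediate B → free catalyst + target (k = 8.09 s⁻¹)
    starting material + target → side product (k = 0.00473 M⁻¹ s⁻¹)
    partner → decomposed reagent (k = 6.95 × 10⁻⁴ s⁻¹)

In north-west at 3.0 h, target plus half the side product came to 8.82 mM, against my 8.90 mM, and decomposed reagent stood at 11.2 mM. A neighbour of north-west, charged with 0.20 mM of free catalyst, has Q/C of 2.08 mM. The ledger then gives F = 9.92 mM and a waste of 10.1 mM. That neighbour held 10.1 mM of decomposed reagent at 3.00 h, with 0.019% of its partner left, and its target stood at 98.0%.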